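What is asked of the ochre flask at 2.5 d turns on one crossing: whether solid substrate is still there to feed the solution at that time, or has already gone into it.

| flask | solid substrate | remark | time |
|---|---|---|---|
| ochre | 0.36 M | the very flask that is asked about, followed so far |  |
| teal | 0.54 M | run made earlier |  |
| flask | 0.36 M |  | 2.5 d |

| run | time / h | solid substrate / % | target / % | starting material / % |
|---|---|---|---|---|
| ochre | 1.33 | 94 | 1 | 3 |
| ochre | 4.00 | 92 | 0 | 10 |
| ochre | 8.00 | 88 | 0 | 15 |
| ochre | 10.0 | 83 | 1 | 15 |
| teal | 2.00 | 98 | 0 | 3 |
| teal | 4.00 | 98 | 1 | 5 |
| teal | 10.0 | 88 | 3 | 11 |
| teal | 25.0 | 77 | 0 | 17 |

(each reading ± 2 percentage points)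

1. why nothing more happens at 2.5 d, or that something still does (for what has run out or reacted, a solid counts together with what of it has only dissolved) (all of the solid substrate has reacted / it is still moving / forward and back rates have come level)
2. part of the solid substrate that has turned into other species by 2.5 d (what has only dissolved does not count)
3. how much target there is at 2.5 d, in percent of the solid substrate charged
4. how much starting material there is at 2.5 d, in percent of the solid substrate charged

- percent here means solid substrate units held: one self-condensation product counts as two
- solid substrate is a solid; its amount is given per volume of the solution
- reactions considered so far: starting material -> target; solid substrate <-> starting material; starting material <-> dormant form; starting material + 2 target -> 3 target; 2 starting material -> self-condensation product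
- at the start none of the solid substrate is in solution
- what has only dissolved of solid substrate counts as not reacted
- the reaction counts as stopped when no species that holds the solid substrate changes by six tenths of a point or more over the second half of the time
- what has gone from starting material into another species counts as reacted, even if it can come back
- starting material means what is dissolved; the solid is not counted in it

Target readings do not enter this crossing, since they stay near the scatter of 2 percentage points; the charge enters in proportion. The solid readings carry the reckoning, and in the teal run an error of 2 points stands against a fall of 23 points by 25.0 h. By 10.0 h the ochre run has lost 0.00612 M h⁻¹ and the teal run 0.00648 M h⁻¹, level within that scatter despite the different charges, so the supply reads as zero order in the solid. Over its longest stretch the teal run gives 0.00497 M h⁻¹; this mean fall of c(solid substrate) per hour is an average over a course that bends, not a rate at any one moment, and it reads lower than the earlier figure. The ochre charge divided by it gives a rough clearing time of 3.02 d, later than 2.5 d, so the reckoning here is that solid substrate remains in the ochre flask and that flask is still moving.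

The forecast gives it is still moving, with 20% converted, 3% target and 24% starting material: “probably still moving slowly”.

The ochre flask gives it is still moving, with 20.6% converted, 2.62% target and 35.9% starting material.

    starting material → target (k = 4.50 × 10⁻⁷ s⁻¹)
    solid substrate ⇌ starting material, rate k2*(cs2 - [starting material]) while solid is left; crystals form when [starting material] > cs2 (solubility = 0.160 M, k = 1.40 × 10⁻⁵ s⁻¹)
    starting material ⇌ dormant form (K = 0.280, k = 1.90 × 10⁻⁵ s⁻¹)
    starting material + 2 target → 3 target (k = 7.60 × 10⁻⁴ M⁻² s⁻¹)
    2 starting material → self-condensation product (k = 6.90 × 10⁻⁶ M⁻¹ s⁻¹)

In the ochre flask solid substrate stands at 43.5% at 2.50 d, so its mean fall up to then is 0.00339 M h⁻¹, lower than the 0.00497 M h⁻¹ read from the teal run. For the neighbour flask charged with 0.14 M, the mean fall 0.00497 M h⁻¹ gives a rough clearing time of 1.17 d, earlier than 2.5 d, and that flask holds 0% solid substrate at 2.50 d.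

(Readings and results were computed from invented constants; noise was put on by code.)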